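**Retrosynthetic overview**

1. Target 16 ⇒ cut the two enol‑ester C–O bonds: atromentin 9 plus two Z‑epoxyacyl units (lithium salt 14, activated as mixed anhydride 15).
2. Quinone ring of 9 (made as its dimethyl ether 8) ⇒ two C(aryl)–C(=O) bonds: ring‑expanding head‑to‑tail [3+3] dimerisation of the arylhydroxycyclopropenone 5 (three‑membered ring → six‑membered ring), the key step.
3. 5 ⇒ aryl–C3 bond: Friedel–Crafts reaction of anisole 2 with tetrachlorocyclopropene 1.
4. 14 ⇒ oxirane by catalytic asymmetric epoxidation of the Z,E‑dienoate 12; 12 ⇒ C3–C4 Suzuki bond between Z‑iodoacrylate 10 and E‑propenylboronic acid 11.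
5. Ring order: cyclopropenone (step 1) → quinone ring (step 2); the oxiranes (step 5) are made on the side chain before the final coupling (step 7).

Assumption: tetrachlorocyclopropene, ethyl (Z)‑3‑iodoacrylate, (E)‑prop‑1‑enylboronic acid and the L‑fructose‑derived (ent‑)Shi ketone are taken as purchasable.

**Route**

Step 1
Reactants: 1 tetrachlorocyclopropene; 2 anisole
Product: 5 2-hydroxy-3-(4-methoxyphenyl)cycloprop-2-en-1-one, via trichlorocyclopropenium tetrachloroaluminate 3 (not isolated), via aryltrichlorocyclopropene 4 (not isolated)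
Conditions: 1 (1.2 equiv), AlCl3 (1.25 equiv), CH2Cl2, rt; then 2 (1.0 equiv), −40 to −10 °C; then ice–H2O/acetone, rt
Reagents that add atoms: water, O
Why: Friedel–Crafts‑type electrophilic aromatic substitution by the aromatic C3Cl3+ cation goes para to OMe and stops after one arylation at low temperature (the aryldichlorocyclopropenium ion is much less electrophilic), and hydrolysis of the remaining C–Cl bonds gives the strongly acidic hydroxycyclopropenone, isolated by bicarbonate extraction and acidification.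

Step 2
Reactants: 5 2-hydroxy-3-(4-methoxyphenyl)cycloprop-2-en-1-one (two molecules)
Product: 8 2,5-dihydroxy-3,6-bis(4-methoxyphenyl)cyclohexa-2,5-diene-1,4-dione, via silyloxycyclopropenone 6 (not isolated), via bis(silyloxy)quinone 7 (not isolated)
Conditions: BSA (1.1 equiv), toluene, rt; then Ni(cod)2 (10 mol %), P(OPh)3 (20 mol %), 60 °C; then 1 M HCl, THF, rt
Reagents that add atoms: none
Why: Proposed new method: after in‑flask O‑silylation (removes the acidic OH, giving 6), zerovalent nickel inserts into the strained C(=O)–C(aryl) bond of 6 to give a nickelacyclobutenone, a second molecule of 6 is opened the same way and the two C3 units are joined head‑to‑tail by two acyl–C(aryl) reductive eliminations (polarity‑matched: the aryl‑bearing carbon is the nucleophilic enol‑ether β‑carbon, the acyl carbon the electrophile), so two three‑membered rings are expanded into the six‑membered 1,4‑benzoquinone ring of 7, which the acidic work‑up desilylates to 8 (no stereocentre is formed); closest known reaction type: transition‑metal C–C activation of cyclopropenones, namely the zerovalent‑nickel dimerisation of diphenylcyclopropenone to tetraphenyl‑1,4‑benzoquinone and the rhodium‑catalysed [3+2] ring expansion of cyclopropenones with alkynes, neither shown for an unsymmetrical aryl/siloxy cyclopropenone where head‑to‑tail selectivity is required.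

Step 3
Reactants: 8 2,5-dihydroxy-3,6-bis(4-methoxyphenyl)cyclohexa-2,5-diene-1,4-dione
Product: 9 atromentin [2,5-dihydroxy-3,6-bis(4-hydroxyphenyl)cyclohexa-2,5-diene-1,4-dione]
Conditions: BBr3 (6 equiv), CH2Cl2, −78 °C to rt; then H2O
Reagents that add atoms: none
Why: BBr3 aryl methyl ether cleavage (bromide attacks the O‑methyl of the boron‑complexed ether) leaves the hydroxyquinone core intact, and the borate esters are hydrolysed on work‑up.

Step 4
Reactants: 10 ethyl (2Z)-3-iodoprop-2-enoate; 11 (E)-prop-1-en-1-ylboronic acid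
Product: 12 ethyl (2Z,4E)-hexa-2,4-dienoate
Conditions: Pd(PPh3)4 (3 mol %), K2CO3 (2 equiv), THF/H2O, 40 °C
Reagents that add atoms: none
Why: Suzuki–Miyaura coupling in which both alkenyl partners react with retention of geometry, the Z‑iodoacrylate adding oxidatively to zerovalent palladium under conditions mild enough not to isomerise the 2Z bond.

Step 5
Reactants: 12 ethyl (2Z,4E)-hexa-2,4-dienoate
Product: 13 ethyl (2Z)-3-[(2S,3S)-3-methyloxiran-2-yl]prop-2-enoate
Conditions: ent‑Shi ketone (L‑fructose‑derived, 30 mol %), Oxone (2KHSO5·KHSO4·K2SO4), K2CO3, Bu4NHSO4 (cat.), MeCN/DMM–aq. Na2B4O7 buffer (pH 10.5), 0 °C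
Reagents that add atoms: potassium peroxymonosulfate (active part of Oxone), [K+].[O-]S(=O)(=O)OO
Why: Shi asymmetric epoxidation, in which the chiral dioxirane attacks only the electron‑richer trans 4,5‑double bond (the Z‑enoate bond is electron‑poor) through the spiro transition state; the L‑fructose‑derived ketone gives the (4S,5S)‑trans‑epoxide, mirroring the R,R epoxides obtained from trans olefins with the D‑fructose ketone.

Step 6
Reactants: 13 ethyl (2Z)-3-[(2S,3S)-3-methyloxiran-2-yl]prop-2-enoate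
Product: 14 lithium (2Z)-3-[(2S,3S)-3-methyloxiran-2-yl]prop-2-enoate
Conditions: LiOH·H2O (1.0 equiv), THF/H2O, 0 °C to rt; freeze‑dry
Reagents that add atoms: lithium hydroxide, [Li+].[OH-]
Why: Ester saponification under non‑acidic conditions; the product is kept as its dry lithium salt because the free Z‑epoxy acid lactonises, and neither the oxirane stereocentres nor the Z bond are touched.

Step 7
Reactants: 9 atromentin; 14 lithium (2Z)-3-[(2S,3S)-3-methyloxiran-2-yl]prop-2-enoate (2.3 equiv)
Product: 16 atromentin 2,5-bis[(2Z,4S,5S)-4,5-epoxyhex-2-enoate] (target CNP0407724.1), via mixed anhydride 15 (not isolated)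
Conditions: 14, 2,4,6-trichlorobenzoyl chloride (2.2 equiv), THF, 0 °C; then 9, iPr2NEt (2.1 equiv), THF/DMF, −20 to 0 °C
Reagents that add atoms: none
Why: Yamaguchi‑type mixed‑anhydride acylation without DMAP, in which two equivalents of amine deprotonate only the vinylogous‑acid 2,5‑hydroxyls (pKa about 3–5, phenols about 10) and these oxyanions attack the unhindered enoyl carbonyl of 15, so the phenols stay free; no stereocentre is involved, and coupling two units of about 95% ee gives 16 of >99% ee with about 5% of the (S,S)/(R,R) diastereomer, removed by chromatography.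

**Compound list**

1 | tetrachlorocyclopropene (1,2,3,3-tetrachlorocycloprop-1-ene) | ClC1=C(Cl)C1(Cl)Cl | starting material
2 | anisole (methoxybenzene) | COc1ccccc1 | starting material
3 | trichlorocyclopropenium tetrachloroaluminate | ClC1=C(Cl)[C+]1Cl.Cl[Al-](Cl)(Cl)Cl | intermediate
4 | 1-methoxy-4-(2,3,3-trichlorocycloprop-1-en-1-yl)benzene | COc1ccc(cc1)C1=C(Cl)C1(Cl)Cl | intermediate
5 | 2-hydroxy-3-(4-methoxyphenyl)cycloprop-2-en-1-one | COc1ccc(cc1)C1=C(O)C1=O | intermediate
6 | 2-(4-methoxyphenyl)-3-(trimethylsilyloxy)cycloprop-2-en-1-one | COc1ccc(cc1)C1=C(O[Si](C)(C)C)C1=O | intermediate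
7 | 2,5-bis(4-methoxyphenyl)-3,6-bis(trimethylsilyloxy)cyclohexa-2,5-diene-1,4-dione | COc1ccc(cc1)C1=C(O[Si](C)(C)C)C(=O)C(c2ccc(OC)cc2)=C(O[Si](C)(C)C)C1=O | intermediate
8 | 2,5-dihydroxy-3,6-bis(4-methoxyphenyl)cyclohexa-2,5-diene-1,4-dione (atromentin 4,4''-dimethyl ether) | COc1ccc(cc1)C1=C(O)C(=O)C(c2ccc(OC)cc2)=C(O)C1=O | intermediate
9 | atromentin, 2,5-dihydroxy-3,6-bis(4-hydroxyphenyl)cyclohexa-2,5-diene-1,4-dione | Oc1ccc(cc1)C1=C(O)C(=O)C(c2ccc(O)cc2)=C(O)C1=O | intermediate
10 | ethyl (2Z)-3-iodoprop-2-enoate | CCOC(=O)/C=C\I | starting material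
11 | (E)-prop-1-en-1-ylboronic acid | C/C=C/B(O)O | starting material
12 | ethyl (2Z,4E)-hexa-2,4-dienoate | C/C=C/C=C\C(=O)OCC | intermediate
13 | ethyl (2Z)-3-[(2S,3S)-3-methyloxiran-2-yl]prop-2-enoate | C[C@@H]1O[C@H]1/C=C\C(=O)OCC | intermediate
14 | lithium (2Z)-3-[(2S,3S)-3-methyloxiran-2-yl]prop-2-enoate | C[C@@H]1O[C@H]1/C=C\C(=O)[O-].[Li+] | intermediate
15 | (2Z)-3-[(2S,3S)-3-methyloxiran-2-yl]prop-2-enoic 2,4,6-trichlorobenzoic anhydride | C[C@@H]1O[C@H]1/C=C\C(=O)OC(=O)c1c(Cl)cc(Cl)cc1Cl | intermediate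
16 | 2,5-bis(4-hydroxyphenyl)-3,6-dioxocyclohexa-1,4-diene-1,4-diyl bis{(2Z)-3-[(2S,3S)-3-methyloxiran-2-yl]prop-2-enoate} | C[C@@H]1O[C@H]1/C=C\C(=O)OC1=C(c2ccc(O)cc2)C(=O)C(OC(=O)/C=C\[C@@H]2O[C@H]2C)=C(c2ccc(O)cc2)C1=O | target

**Step count and risks**

Total steps: 7. Longest linear sequence: 4 steps (1/2 → 5 → 8 → 9 → 16, or 10/11 → 12 → 13 → 14 → 16).

Steps most likely to fail:

Step 2 (the proposed new step). Risks are decarbonylation of 6 to the siloxyalkyne, the 2,6‑regioisomer, or catalyst death. The fallback uses known, classical chemistry; it sets out from anisole 2 and comes back to the route at 8. Anisole 2 is added twice to 1,4‑benzoquinone with AlCl3 (excess quinone re‑oxidises the hydroquinone adducts) to give 2,5-bis(4-methoxyphenyl)cyclohexa-2,5-diene-1,4-dione F4. Bromination (Br2, AcOH) of the two free ring positions gives 3,6-dibromo-2,5-bis(4-methoxyphenyl)cyclohexa-2,5-diene-1,4-dione F5. KOH in aqueous methanol, then acid, replaces both vinylic bromides by addition–elimination and gives 8, which continues with step 3.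

Step 7. Risks are acylation of the phenols, acyl transfer from the labile acyloxyquinone, and lactonisation of the acid unit. The fallback sets out from 9 and comes back at 16 by way of phenol protection. TBSCl/imidazole in DMF silylates all four hydroxyls to give 2,5-bis[4-(tert-butyldimethylsilyloxy)phenyl]-3,6-bis(tert-butyldimethylsilyloxy)cyclohexa-2,5-diene-1,4-dione F6. AcOH/THF/H2O cleaves only the two very labile quinone O–silyl groups (silyl esters of a vinylogous acid) to give 2,5-bis[4-(tert-butyldimethylsilyloxy)phenyl]-3,6-dihydroxycyclohexa-2,5-diene-1,4-dione F7. Acylation with 15 as in step 7 (now with no competing phenol) gives the bis‑silyl diester 2,5-bis[4-(tert-butyldimethylsilyloxy)phenyl]-3,6-dioxocyclohexa-1,4-diene-1,4-diyl bis{(2Z)-3-[(2S,3S)-3-methyloxiran-2-yl]prop-2-enoate} F8. Et3N·3HF in THF at 0 °C removes the aryl silyl ethers to give 16.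

Step 1. Risks are over‑arylation of the very reactive anisole (di‑ and triarylcyclopropenium salts) and incomplete hydrolysis. The fallback sets out from anisole 2 and comes back at 5, making the three‑membered ring by ring contraction instead. Friedel–Crafts reaction of 2 with commercial 3,4-dichlorocyclobut-3-ene-1,2-dione (AlCl3, CH2Cl2, 0 °C; the second substitution is slow) gives 3-chloro-4-(4-methoxyphenyl)cyclobut-3-ene-1,2-dione F1. Hydrolysis (aqueous AcOH, reflux) gives 3-hydroxy-4-(4-methoxyphenyl)cyclobut-3-ene-1,2-dione F2. BSA gives its silyl ester 3-(4-methoxyphenyl)-4-(trimethylsilyloxy)cyclobut-3-ene-1,2-dione F3. Irradiation (254 nm, benzene) extrudes CO, as in the photodecarbonylation of bis(trimethylsilyl) squarate to the deltate, to give 6, which is hydrolysed to 5 on aqueous work‑up or taken directly into the nickel stage of step 2.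

Further compounds
F1 | step 1 | 3-chloro-4-(4-methoxyphenyl)cyclobut-3-ene-1,2-dione | COc1ccc(cc1)C1=C(Cl)C(=O)C1=O
F2 | step 1 | 3-hydroxy-4-(4-methoxyphenyl)cyclobut-3-ene-1,2-dione | COc1ccc(cc1)C1=C(O)C(=O)C1=O
F3 | step 1 | 3-(4-methoxyphenyl)-4-(trimethylsilyloxy)cyclobut-3-ene-1,2-dione | COc1ccc(cc1)C1=C(O[Si](C)(C)C)C(=O)C1=O
F4 | step 2 | 2,5-bis(4-methoxyphenyl)cyclohexa-2,5-diene-1,4-dione | COc1ccc(cc1)C1=CC(=O)C(c2ccc(OC)cc2)=CC1=O
F5 | step 2 | 3,6-dibromo-2,5-bis(4-methoxyphenyl)cyclohexa-2,5-diene-1,4-dione | COc1ccc(cc1)C1=C(Br)C(=O)C(c2ccc(OC)cc2)=C(Br)C1=O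
F6 | step 7 | 2,5-bis[4-(tert-butyldimethylsilyloxy)phenyl]-3,6-bis(tert-butyldimethylsilyloxy)cyclohexa-2,5-diene-1,4-dione | CC(C)(C)[Si](C)(C)Oc1ccc(cc1)C1=C(O[Si](C)(C)C(C)(C)C)C(=O)C(c2ccc(O[Si](C)(C)C(C)(C)C)cc2)=C(O[Si](C)(C)C(C)(C)C)C1=O
F7 | step 7 | 2,5-bis[4-(tert-butyldimethylsilyloxy)phenyl]-3,6-dihydroxycyclohexa-2,5-diene-1,4-dione | CC(C)(C)[Si](C)(C)Oc1ccc(cc1)C1=C(O)C(=O)C(c2ccc(O[Si](C)(C)C(C)(C)C)cc2)=C(O)C1=O
F8 | step 7 | 2,5-bis[4-(tert-butyldimethylsilyloxy)phenyl]-3,6-dioxocyclohexa-1,4-diene-1,4-diyl bis{(2Z)-3-[(2S,3S)-3-methyloxiran-2-yl]prop-2-enoate} | C[C@@H]1O[C@H]1/C=C\C(=O)OC1=C(c2ccc(O[Si](C)(C)C(C)(C)C)cc2)C(=O)C(OC(=O)/C=C\[C@@H]2O[C@H]2C)=C(c2ccc(O[Si](C)(C)C(C)(C)C)cc2)C1=O
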